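The route rests on cutting the C2–C3 bond of the dihydrofuran ring back to an achiral aryl benzyl ether. C2–H of the target is both alpha to the ring oxygen O1 and benzylic to the trimethoxyphenyl ring. It sits 1,5 to C3 across the O1–C7a–C3a edge of the benzo ring. A chiral dirhodium donor/donor carbene generated at C3 (from the methyl ketone hydrazone) inserts into this hydridic C–H bond, closing the five-membered ring and setting both stereocentres in one operation. Acid equilibration at C2 then gives the trans isomer. The allyl ether that masks O6 throughout is finally transposed to C5 by aromatic Claisen rearrangement.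

Key step: step 4

Remark on numbering: benzofuran numbering (O1, C2, C3, C3a, C4 to C7, C7a) is used throughout, also for the corresponding atoms of the open-chain precursors.
Assumption: Rh2(S-PTAD)4 is taken to be the catalyst enantiomer that delivers 3S. If the sense of induction is the opposite, the equally available Rh2(R-PTAD)4 is used and nothing else changes.

Step 1
Reactants: 1 2,4-dihydroxyacetophenone; 2 allyl bromide
Product: 3 1-[4-(allyloxy)-2-hydroxyphenyl]ethanone
Conditions: K2CO3 (1.1 equiv), acetone, reflux
Reagents that add atoms: allyl bromide (2), C=CCBr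
Why: Williamson etherification, in which the 2-OH is held in a hydrogen bond to the acetyl carbonyl and is the poorer nucleophile, so one equivalent of allyl bromide should alkylate only the 4-OH; no stereocentre is formed.

Step 2
Reactants: 3 1-[4-(allyloxy)-2-hydroxyphenyl]ethanone; 4 3,4,5-trimethoxybenzyl chloride
Product: 5 1-[4-(allyloxy)-2-[(3,4,5-trimethoxybenzyl)oxy]phenyl]ethanone
Conditions: K2CO3 (1.5 equiv), DMF, 70 °C
Reagents that add atoms: 3,4,5-trimethoxybenzyl chloride (4), COc1cc(CCl)cc(OC)c1OC
Why: Williamson etherification in a polar aprotic solvent with heating should break the chelate and alkylate the remaining 2-OH with the reactive benzylic chloride, which places the future C2 methylene 1,5 to the carbonyl carbon (future C3).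

Step 3
Reactants: 5 1-[4-(allyloxy)-2-[(3,4,5-trimethoxybenzyl)oxy]phenyl]ethanone; 6 hydrazine monohydrate
Product: 7 (E)-hydrazone of ketone 5
Conditions: N2H4·H2O (10 equiv), AcOH (cat.), EtOH, reflux, Ar
Reagents that add atoms: hydrazine monohydrate (6), NN.O
Why: Ketone–hydrazine condensation, in which the excess of hydrazine suppresses azine formation and exclusion of air prevents diimide reduction of the allyl group; the C=N geometry is of no consequence because it is lost in step 4.

Step 4
Reactants: 7 (E)-hydrazone of ketone 5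
Product: 10 (2R,3S)-6-(allyloxy)-3-methyl-2-(3,4,5-trimethoxyphenyl)-2,3-dihydrobenzofuran (2,3-cis), via diazoalkane 8 (not isolated), via rhodium carbene 9 (not isolated)
Conditions: MnO2 (8 equiv), CH2Cl2, 0 °C; filter (Celite); filtrate added dropwise to Rh2(S-PTAD)4 (1 mol%), CH2Cl2, −20 °C
Reagents that add atoms: none
Why: MnO2 dehydrogenates the hydrazone to diazoalkane 8, which loses N2 on the dirhodium catalyst to give the aryl/methyl (donor/donor) carbene 9 at C3; this takes up the hydridic C2–H as hydride, and the developing oxocarbenium/benzylic centre collapses onto C3 before it can rotate, forming the C2–C3 bond. The closest known reaction type is the enantioselective intramolecular C–H insertion of donor/donor rhodium carbenes into benzylic ether C–H bonds, an established entry to 2,3-disubstituted 2,3-dihydrobenzofurans. The dihydrofuran ring closes in the 1,5-insertion mode, through a compact cyclic array made up of C3, C3a, C7a, O1, C2 and the migrating hydrogen. The configuration at C3 (S) is fixed by the chiral pocket of the four (S)-(1-adamantyl)(N-phthalimido)acetate ligands, which leaves one carbene face open, and C2 is set relative to it by the nearly concerted hydride transfer and C–C closure, which places aryl and methyl cis (2R,3S). The step needs chemoselectivity for insertion over 1,2-hydride shift from the methyl group (styrene), azine formation and attack on the allyl group. The doubly activated C2–H next to an electron-rich arene, the bulky carboxylate ligands, the low temperature and the slow addition secure the first two, and the allyl ether sits para to the carbene-bearing carbon, out of intramolecular reach.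

Step 5
Reactants: 10 (2R,3S)-6-(allyloxy)-3-methyl-2-(3,4,5-trimethoxyphenyl)-2,3-dihydrobenzofuran
Product: 12 (2S,3S)-6-(allyloxy)-3-methyl-2-(3,4,5-trimethoxyphenyl)-2,3-dihydrobenzofuran (2,3-trans), via ring-opened benzylic cation 11 (not isolated)
Conditions: TFA (5 equiv), CH2Cl2, 0 °C to rt
Reagents that add atoms: none
Why: Acid-catalysed epimerisation by reversible SN1 ring opening, in which protonation of O1 ionises the C2–O1 bond to the 3,4,5-trimethoxybenzylic cation 11 and fast, reversible reclosure by the phenol should drain C2 into the thermodynamically preferred 2,3-trans arrangement (2S) under control of the untouched C3 stereocentre.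

Step 6
Reactants: 12 (2S,3S)-6-(allyloxy)-3-methyl-2-(3,4,5-trimethoxyphenyl)-2,3-dihydrobenzofuran
Product: 14 (2S,3S)-5-allyl-3-methyl-2-(3,4,5-trimethoxyphenyl)-2,3-dihydrobenzofuran-6-ol (target), via ortho-dienone 13 (not isolated)
Conditions: PhNEt2, 200 °C, sealed tube, Ar
Reagents that add atoms: none
Why: Aromatic Claisen rearrangement ([3,3]-sigmatropic shift, then tautomerisation of dienone 13), which should favour C5 over C7 because C7 is flanked by two oxygens, the meta-alkoxy donor O1 directs migration to the position para to it and the fused five-membered ring localises double-bond character in C5–C6; neither stereocentre takes part.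

Compound list
1 | 2,4-dihydroxyacetophenone | CC(=O)c1ccc(O)cc1O | starting material
2 | allyl bromide | C=CCBr | starting material
3 | 1-[4-(allyloxy)-2-hydroxyphenyl]ethanone | CC(=O)c1ccc(OCC=C)cc1O | intermediate
4 | 3,4,5-trimethoxybenzyl chloride | COc1cc(CCl)cc(OC)c1OC | starting material
5 | 1-[4-(allyloxy)-2-[(3,4,5-trimethoxybenzyl)oxy]phenyl]ethanone | CC(=O)c1ccc(OCC=C)cc1OCc1cc(OC)c(OC)c(OC)c1 | intermediate
6 | hydrazine monohydrate | NN.O | starting material
7 | (E)-{1-[4-(allyloxy)-2-[(3,4,5-trimethoxybenzyl)oxy]phenyl]ethylidene}hydrazine | C/C(=N\N)c1ccc(OCC=C)cc1OCc1cc(OC)c(OC)c(OC)c1 | intermediate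
8 | 4-(allyloxy)-1-(1-diazoethyl)-2-[(3,4,5-trimethoxybenzyl)oxy]benzene (not isolated) | CC(=[N+]=[N-])c1ccc(OCC=C)cc1OCc1cc(OC)c(OC)c(OC)c1 | intermediate
9 | rhodium carbene derived from 8 (not isolated; second rhodium and carboxylate ligands of the catalyst not drawn) | CC(=[Rh])c1ccc(OCC=C)cc1OCc1cc(OC)c(OC)c(OC)c1 | intermediate
10 | (2R,3S)-6-(allyloxy)-3-methyl-2-(3,4,5-trimethoxyphenyl)-2,3-dihydrobenzofuran (cis) | C=CCOc1ccc2c(c1)O[C@@H](c1cc(OC)c(OC)c(OC)c1)[C@H]2C | intermediate
11 | ring-opened cation, 2-[4-(allyloxy)-2-hydroxyphenyl]-1-(3,4,5-trimethoxyphenyl)propan-1-ylium, methyl-bearing carbon unchanged (not isolated) | C=CCOc1ccc([C@H](C)[CH+]c2cc(OC)c(OC)c(OC)c2)c(O)c1 | intermediate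
12 | (2S,3S)-6-(allyloxy)-3-methyl-2-(3,4,5-trimethoxyphenyl)-2,3-dihydrobenzofuran (trans) | C=CCOc1ccc2c(c1)O[C@H](c1cc(OC)c(OC)c(OC)c1)[C@H]2C | intermediate
13 | (2S,3S)-5-allyl-3-methyl-2-(3,4,5-trimethoxyphenyl)-2,3-dihydrobenzofuran-6(5H)-one, C5 epimers (not isolated) | C=CCC1C=C2C(=CC1=O)O[C@H](c1cc(OC)c(OC)c(OC)c1)[C@H]2C | intermediate
14 | (2S,3S)-5-allyl-3-methyl-2-(3,4,5-trimethoxyphenyl)-2,3-dihydrobenzofuran-6-ol | C=CCc1cc2c(cc1O)O[C@H](c1cc(OC)c(OC)c(OC)c1)[C@H]2C | target

Total step count: 6. Longest linear sequence: 6 steps (1 to 14).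

Steps most likely to fail

1. Step 4.
- **What may go wrong:** the rhodium carbene may collapse by 1,2-hydride shift from the methyl group. The labile diazoalkane may dimerise to the azine before it meets the catalyst. The small methyl donor may allow poor facial discrimination.
- **Fallback (sets out from 5, comes back at 12):** the same C2–C3 bond is closed photochemically and the enantiomers are separated afterwards. Irradiation of ketone 5 (365 nm, degassed benzene, rt) should proceed by delta-hydrogen abstraction from the benzylic OCH2 group and collapse of the 1,5-biradical (Norrish–Yang-type cyclisation). This should give racemic 6-(allyloxy)-3-methyl-2-(3,4,5-trimethoxyphenyl)-2,3-dihydrobenzofuran-3-ol F1 as a mixture of diastereomers. Ionic deoxygenation (Et3SiH, TFA, CH2Cl2, 0 °C to rt), in which the acid also equilibrates C2, should give racemic trans-6-(allyloxy)-3-methyl-2-(3,4,5-trimethoxyphenyl)-2,3-dihydrobenzofuran F2. Preparative chromatography on a chiral stationary phase should then deliver the (2S,3S) enantiomer 12.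

2. Step 6.
- **What may go wrong:** poor regioselectivity, with part of the allyl group migrating to C7 between the two oxygens and giving phenols that are hard to separate.
- **Fallback (sets out from 12, comes back at 14):** the allyl group is removed and brought back by cross-coupling at a halogen that marks C5. Tsuji–Trost deallylation (Pd(PPh3)4, morpholine, THF, rt) should give (2S,3S)-3-methyl-2-(3,4,5-trimethoxyphenyl)-2,3-dihydrobenzofuran-6-ol F3. Iodination with N-iodosuccinimide (MeCN, −20 °C) should take place at C5, which is ortho to the hydroxyl, para to O1 and less hindered than C7, to give (2S,3S)-5-iodo-3-methyl-2-(3,4,5-trimethoxyphenyl)-2,3-dihydrobenzofuran-6-ol F4. Suzuki–Miyaura coupling with allylboronic acid pinacol ester (Pd(dppf)Cl2, K2CO3, dioxane/water, 80 °C) should give 14.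

3. Step 5.
- **What may go wrong:** ionisation may be sluggish with the only moderately cation-stabilising trimethoxyphenyl group. The configuration at C3 may be lost through 1,2-hydride shift or through proton loss and reprotonation of the cation. The acid may also damage the allyl ether.
- **Fallback (sets out from 2 and 4, comes back at 12):** the correctable centre is moved from C2 to C3 by carrying an ester in place of the methyl group, so that trans is reached with base, and the same C2–C3 ring closure is kept.
  - Commercial methyl 2-(2,4-dihydroxyphenyl)acetate F5 is allylated with 2 at the less hindered 4-OH (K2CO3, acetone) to give methyl 2-[4-(allyloxy)-2-hydroxyphenyl]acetate F6.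
  - F6 is alkylated with 4 (K2CO3, DMF) to give methyl 2-[4-(allyloxy)-2-[(3,4,5-trimethoxybenzyl)oxy]phenyl]acetate F7.
  - Regitz diazo transfer (4-acetamidobenzenesulfonyl azide, DBU, MeCN) should give methyl 2-[4-(allyloxy)-2-[(3,4,5-trimethoxybenzyl)oxy]phenyl]-2-diazoacetate F8.
  - Donor/acceptor carbene C–H insertion follows, with Rh2(R-PTTL)4 (dirhodium tetrakis[N-phthaloyl-(R)-tert-leucinate], or its enantiomer, whichever gives 2S) in toluene at −60 °C. The carbene has no beta-hydrogen to shift. It should give methyl (2S,3R)-6-(allyloxy)-2-(3,4,5-trimethoxyphenyl)-2,3-dihydrobenzofuran-3-carboxylate F9 (cis).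
  - NaOMe in MeOH should epimerise C3 to give methyl (2S,3S)-6-(allyloxy)-2-(3,4,5-trimethoxyphenyl)-2,3-dihydrobenzofuran-3-carboxylate F10 (trans).
  - LiAlH4 (THF, 0 °C) should give [(2S,3R)-6-(allyloxy)-2-(3,4,5-trimethoxyphenyl)-2,3-dihydrobenzofuran-3-yl]methanol F11.
  - TsCl in pyridine should give [(2S,3R)-6-(allyloxy)-2-(3,4,5-trimethoxyphenyl)-2,3-dihydrobenzofuran-3-yl]methyl 4-methylbenzenesulfonate F12.
  - LiEt3BH (THF, 0 °C to rt) should reduce F12 to 12.

Further compounds
F1 | step 4 | 6-(allyloxy)-3-methyl-2-(3,4,5-trimethoxyphenyl)-2,3-dihydrobenzofuran-3-ol (racemic, diastereomer mixture, stereocentres undefined) | C=CCOc1ccc2c(c1)OC(c1cc(OC)c(OC)c(OC)c1)C2(C)O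
F2 | step 4 | racemic trans-6-(allyloxy)-3-methyl-2-(3,4,5-trimethoxyphenyl)-2,3-dihydrobenzofuran (both enantiomers written) | C=CCOc1ccc2c(c1)O[C@H](c1cc(OC)c(OC)c(OC)c1)[C@H]2C.C=CCOc1ccc2c(c1)O[C@@H](c1cc(OC)c(OC)c(OC)c1)[C@@H]2C
F3 | step 6 | (2S,3S)-3-methyl-2-(3,4,5-trimethoxyphenyl)-2,3-dihydrobenzofuran-6-ol | Oc1ccc2c(c1)O[C@H](c1cc(OC)c(OC)c(OC)c1)[C@H]2C
F4 | step 6 | (2S,3S)-5-iodo-3-methyl-2-(3,4,5-trimethoxyphenyl)-2,3-dihydrobenzofuran-6-ol | Ic1cc2c(cc1O)O[C@H](c1cc(OC)c(OC)c(OC)c1)[C@H]2C
F5 | step 5 | methyl 2-(2,4-dihydroxyphenyl)acetate | COC(=O)Cc1ccc(O)cc1O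
F6 | step 5 | methyl 2-[4-(allyloxy)-2-hydroxyphenyl]acetate | COC(=O)Cc1ccc(OCC=C)cc1O
F7 | step 5 | methyl 2-[4-(allyloxy)-2-[(3,4,5-trimethoxybenzyl)oxy]phenyl]acetate | COC(=O)Cc1ccc(OCC=C)cc1OCc1cc(OC)c(OC)c(OC)c1
F8 | step 5 | methyl 2-[4-(allyloxy)-2-[(3,4,5-trimethoxybenzyl)oxy]phenyl]-2-diazoacetate | COC(=O)C(=[N+]=[N-])c1ccc(OCC=C)cc1OCc1cc(OC)c(OC)c(OC)c1
F9 | step 5 | methyl (2S,3R)-6-(allyloxy)-2-(3,4,5-trimethoxyphenyl)-2,3-dihydrobenzofuran-3-carboxylate (cis) | C=CCOc1ccc2c(c1)O[C@H](c1cc(OC)c(OC)c(OC)c1)[C@@H]2C(=O)OC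
F10 | step 5 | methyl (2S,3S)-6-(allyloxy)-2-(3,4,5-trimethoxyphenyl)-2,3-dihydrobenzofuran-3-carboxylate (trans) | C=CCOc1ccc2c(c1)O[C@H](c1cc(OC)c(OC)c(OC)c1)[C@H]2C(=O)OC
F11 | step 5 | [(2S,3R)-6-(allyloxy)-2-(3,4,5-trimethoxyphenyl)-2,3-dihydrobenzofuran-3-yl]methanol | C=CCOc1ccc2c(c1)O[C@H](c1cc(OC)c(OC)c(OC)c1)[C@H]2CO
F12 | step 5 | [(2S,3R)-6-(allyloxy)-2-(3,4,5-trimethoxyphenyl)-2,3-dihydrobenzofuran-3-yl]methyl 4-methylbenzenesulfonate | C=CCOc1ccc2c(c1)O[C@H](c1cc(OC)c(OC)c(OC)c1)[C@H]2COS(=O)(=O)c1ccc(C)cc1
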